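## The problem

The target 19 is a 4-aryl-1-tetralone. Ring B (the cyclohexanone) is fused to the 6,7-dimethoxybenzene ring A along C4a–C8a and carries a 3-hydroxy-4-methoxyphenyl group (ring C) at C4 and methyl groups at C2 and C3 (numbering: C1 carbonyl, C4 aryl-bearing carbon). The three contiguous stereocentres are 2S, 3R and 4R: the two methyl groups are trans, and the C3 methyl is cis to the C4 aryl group. C2 is α to the ketone, and its trans arrangement (both methyls equatorial, aryl pseudoaxial) is the thermodynamic one, so it can be left to equilibration. C3 has no acidic hydrogen, must be made early as one enantiomer, and is the only centre available to control C4. C4–H is doubly benzylic and, through ring A, vinylogous to the C1 ketone, so strong base or long heating can scramble it. The aryl ketone can be over-reduced by hydrogen, and the one free phenol must stay distinct from three methyl ethers. The opening lies in the neighbours of C3: C2 is already α to the C1 carbonyl, and C4 becomes α to a carbonyl once it bears a removable ester. The chain is then a 3-methylglutarate with a prochiral C3, and C4 is an enolate carbon that palladium can join to C4a of a bromoarene, closing ring B.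

## Retrosynthesis

**19 ⇒ 18 ⇒ 17 (no skeletal bond cut).** The phenol is unmasked last, from benzyl ether 18. The phenol must be protected during the enolate methylation, where a phenoxide would be O-methylated and lose its difference from the three methyl ethers. Benzyl survives amide bases, organomagnesium reagents, palladium catalysis and trifluoroacetic acid. Compound 18 is in turn the thermodynamic C2 epimer of the mixture 17, so C2 needs no kinetic control.

**17 ⇒ 15 (via acid 16) ⇒ 13 (C4–H traded for C4–CO2t-Bu; C2–CH3 cut).** The C4 hydrogen is put back as a tert-butyl ester. The ester is cleaved by acid without attack at the hindered acyl carbon. The acid 16 then loses CO2 through a carbanion conjugated through ring A with the C1 carbonyl, and protonation anti to the C3 methyl sets C4. The C2 methyl is cut next, back to 13. Methylating while C4 is still quaternary leaves C2 as the only enolisable position. After these two moves only C3 matters.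

**13 ⇒ 12 (C4–C4a, the ring-B closure).** Cutting the bond between the ester-bearing carbon and ring A gives the open-chain bromoaryl keto ester 12. The neighbouring cut, C1–C8a by Friedel–Crafts acylation, would need C3 and C4 set together in an acyclic chain. The C4–C4a cut needs C3 alone and treats C4 as a temporary enolate carbon. The forward reaction must couple the C4 ester enolate with C4a–Br while the C2 ketone enolate stays a spectator.

**12 ⇒ 9 + 11 (C1–C8a, acyl–aryl).** The ketone comes from the N-methoxy-N-methylamide 9 and the arylmagnesium 11. Reagent 11 is made by exchanging one of the two equivalent bromines of 10, so the bromine needed for ring closure arrives with the reagent and no regiochemical question arises. The amide stops the addition at the ketone stage. A Friedel–Crafts acylation of 4-bromoveratrole would not tolerate the tert-butyl ester.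

**9 ⇒ 4 + 6 (C4–ring C).** The pendant aryl group is joined to the ester α-carbon by palladium-catalysed arylation of the zinc enolate 8, formed from the lithium enolate 7. This must come before the ketone, because afterwards the molecule holds its own aryl bromide and a second enolisable carbonyl. The new α-centre need not be controlled. Aryl bromide 6 is the benzyl ether of 5.

**4 ⇒ 3 ⇒ 2 ⇒ 1 (end differentiation, then symmetry).** Amide ester 4 comes from the mixed diester 3 by selective aminolysis of the methyl ester. Diester 3 comes from half-ester 2 by tert-butylation of the acid. Half-ester 2 comes from the achiral anhydride 1 by enantioselective methanolysis. The acid arm of 2 becomes the C4 arm and the methyl ester arm becomes C2–C1, which requires the (R)-half-ester.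

## Roads not taken

**Alternative 1:** Ring B is cut at C8a–C1 and C1–C2, with carbon monoxide as C1. Zerovalent palladium inserts into the C–I bond of the diarylmethine ester A2 and CO inserts. The C2 ester enolate then captures the aroylpalladium species to give the β-keto ester A1.
- Merits: two bonds and the carbonyl carbon arrive in one step. C4 is already fixed, so there is no late protonation to trust. The β-keto ester allows clean single methylation at C2 before the ester is lost.
- Weak points: A2 needs two adjacent acyclic stereocentres (the C4 diarylmethine and the C3 methyl) before any ring exists to help. Direct arylation without CO uptake would close a five-membered indane (C2–C8a). An ester enolate must be generated with strong base under CO. The aryl mesylate is a possible second site for oxidative addition.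
- Comparison: this road is better at C4, which is never exposed as a carbanion. The chosen plan offers instead one stereocentre from a cheap prochiral anhydride and a ring closure with no competing ring size.

**Alternative 2:** Ring B is cut at C1–C2 and C3–C4. Irradiation of the 2-benzylbenzaldehyde A4 gives the (E)-dienol, which adds endo to the chiral butenolide A5, anti to the menthyloxy group, and forms the all-cis lactone-fused tetralol A3.
- Merits: it is convergent, forms ring B and four stereocentres at once, and sets the 3,4-cis relation by a pericyclic rule with the auxiliary fixing the absolute sense.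
- Weak points: the two methyl groups arrive as a lactone carbonyl and an acetal carbon. Both must be reduced to CH3 through a 1,4-diol, which tends to close to a tetrahydrofuran on activation. The C1 carbinol must be carried through this and then oxidised. C2 must still be epimerised. The geometry of the aryl-bearing dienol terminus decides C4, and the dienol reketonises quickly.
- Comparison: A3 secures the relative configuration at C3/C4 better than a kinetic protonation can. The chosen plan carries both methyl groups at the right oxidation level from the start, which avoids a multi-step deoxygenation after the cycloaddition, and it needs no photochemistry.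

**Alternative 3:** Ring B is cut at C3=C4. Low-valent titanium from TiCl3 and Zn–Cu couples the diaryl ketone and the methyl ketone of A7 to the dihydronaphthalene A6. After desilylation, a hydrogenation directed by the C1 hydroxyl with [Ir(cod)(PCy3)(py)]PF6 adds H2 to one face. Oxidation at C1 and equilibration at C2 would finish.
- Merits: syn addition of hydrogen makes the 3,4-cis relation a consequence of mechanism, and intramolecular carbonyl coupling is good at six-membered rings with tetrasubstituted alkenes.
- Weak points: titanium is needed in large stoichiometric excess. The benzylic C1–O bond of A7 is at risk of reductive cleavage under those conditions. Two stereocentres (C1, C2) must be bought with an auxiliary aldol, and C1 is destroyed later. Hydrogenation of a hindered, aryl-conjugated tetrasubstituted alkene is slow even when directed.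
- Comparison: this road is stronger on the C3/C4 relation. The chosen plan has a catalytic ring closure, a single source of chirality and fewer redox corrections.

Key step: step 7

Assumption: the quinine-derived dimer (DHQ)2AQN is taken to deliver the (R)-half-ester 2 in the methanolysis of 1; if the sense is the reverse, the quinidine-derived (DHQD)2AQN takes its place and nothing else changes.

## Route

Step 1
Reactants: 1 3-methylglutaric anhydride
Product: 2 (3R)-5-methoxy-3-methyl-5-oxopentanoic acid
Conditions: MeOH (10 equiv), (DHQ)2AQN (cat.), Et2O, −40 °C; acid wash to recover the catalyst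
Reagents that add atoms: methanol, CO
Why: Alkaloid-catalysed enantioselective alcoholysis (desymmetrisation) of a prochiral cyclic anhydride; the quinuclidine nitrogen delivers methanol to one of the two enantiotopic carbonyl groups, which makes C3 a stereocentre because the two arms now differ. If needed, the half-ester could be enriched by crystallising a salt with a chiral amine.

Step 2
Reactants: 2 (3R)-5-methoxy-3-methyl-5-oxopentanoic acid
Product: 3 1-tert-butyl 5-methyl (3S)-3-methylpentanedioate
Conditions: Cl3CC(=NH)Ot-Bu, CH2Cl2–cyclohexane, rt
Reagents that add atoms: tert-butyl 2,2,2-trichloroacetimidate, CC(C)(C)OC(=N)C(Cl)(Cl)Cl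
Why: O-alkylation of a carboxylic acid by a trichloroacetimidate (tert-butyl cation transfer); no acyl transfer occurs, so the two ends stay distinct and C3 is untouched. The descriptor changes from R to S only because the tert-butyl ester outranks the methyl ester.

Step 3
Reactants: 3 1-tert-butyl 5-methyl (3S)-3-methylpentanedioate
Product: 4 tert-butyl (3S)-5-[methoxy(methyl)amino]-3-methyl-5-oxopentanoate
Conditions: MeNH(OMe)·HCl, i-PrMgCl, THF, −20 → 0 °C
Reagents that add atoms: N,O-dimethylhydroxylamine hydrochloride, CNOC.Cl
Why: Direct aminolysis of a methyl ester by the chloromagnesium amide of N,O-dimethylhydroxylamine (Weinreb amide synthesis); the tert-butyl ester is too hindered to react at this temperature, so only the methyl terminus is converted.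

Step 4
Reactants: 5 5-bromo-2-methoxyphenol
Product: 6 2-(benzyloxy)-4-bromo-1-methoxybenzene
Conditions: BnBr, K2CO3, DMF, rt
Reagents that add atoms: benzyl bromide, BrCc1ccccc1
Why: Williamson ether synthesis on a phenoxide.

Step 5
Reactants: 4 tert-butyl (3S)-5-[methoxy(methyl)amino]-3-methyl-5-oxopentanoate; 6 2-(benzyloxy)-4-bromo-1-methoxybenzene
Product: 9 tert-butyl (3S)-2-[3-(benzyloxy)-4-methoxyphenyl]-5-[methoxy(methyl)amino]-3-methyl-5-oxopentanoate (both epimers at the ester α-carbon), via lithium ester enolate 7 (not isolated), via chlorozinc ester enolate 8 (not isolated)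
Conditions: LiN(i-Pr)2 (1.05 equiv), THF, −78 °C; ZnCl2, −78 °C → rt; then 6, Pd(dba)2 (cat.), P(t-Bu)3 (cat.), rt → 50 °C
Reagents that add atoms: none
Why: Palladium-catalysed α-arylation of an ester zinc enolate (Reformatsky-type enolate obtained by transmetalation): the amide base removes the more acidic ester α-hydrogen at −78 °C, and zinc gives an enolate that neither attacks the N-methoxy-N-methylamide nor deprotonates the product, so single arylation is expected. The new α-centre forms without control, which is harmless because it becomes an enolate carbon again in step 7.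

Step 6
Reactants: 9 tert-butyl (3S)-2-[3-(benzyloxy)-4-methoxyphenyl]-5-[methoxy(methyl)amino]-3-methyl-5-oxopentanoate; 10 1,2-dibromo-4,5-dimethoxybenzene
Product: 12 tert-butyl (3S)-2-[3-(benzyloxy)-4-methoxyphenyl]-5-(2-bromo-4,5-dimethoxyphenyl)-3-methyl-5-oxopentanoate (both epimers at the ester α-carbon), via arylmagnesium chloride 11 (not isolated)
Conditions: 10 (2 equiv), i-PrMgCl·LiCl, THF, −15 °C; then 9, −15 → 0 °C; aq NH4Cl
Reagents that add atoms: none
Why: Bromine–magnesium exchange at one of two equivalent C–Br bonds, then acylation of the arylmagnesium by the N-methoxy-N-methylamide (Weinreb ketone synthesis); the magnesium chelate prevents a second addition. The hindered tert-butyl ester is not attacked, and the excess of 11 covers any loss to deprotonation of the α-aryl ester.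

Step 7
Reactants: 12 tert-butyl (3S)-2-[3-(benzyloxy)-4-methoxyphenyl]-5-(2-bromo-4,5-dimethoxyphenyl)-3-methyl-5-oxopentanoate
Product: 13 tert-butyl (2S)-1-[3-(benzyloxy)-4-methoxyphenyl]-6,7-dimethoxy-2-methyl-4-oxo-1,2,3,4-tetrahydronaphthalene-1-carboxylate (either configuration at the quaternary carbon, tetralone C4)
Conditions: LiN(SiMe3)2 (2.3 equiv), Pd2(dba)3 (cat.), P(t-Bu)3 (cat.), toluene (0.02 M), rt → 50 °C
Reagents that add atoms: none
Why: The excess of amide base converts 12 into its bis-enolate (ester enolate at C4, ketone enolate at C2), a form that cannot undergo retro-Michael cleavage of the C3–C4 bond and so protects C3. Zerovalent palladium bearing P(t-Bu)3 adds oxidatively into the C4a–Br bond, the C4 ester enolate replaces bromide on divalent palladium to give a seven-membered palladacycle, and reductive elimination forms the C4–C4a bond. The closest known reaction type is the palladium-catalysed intramolecular α-arylation of ester enolates that builds benzo-fused rings with a quaternary benzylic carbon. Ring B closes as a six-membered carbocycle by C(sp3)–C(sp2) reductive elimination, the tether between the two reacting carbons being C3–C2–C1–C8a. The new stereocentre at C4 is quaternary and forms without control; both epimers are acceptable because C4 is made again by protonation in step 9, and C3, which has no acidic hydrogen, is carried through unchanged. The step needs site selectivity between two enolates, and ring size secures it: C-arylation at C2 would give a benzocyclobutenone and O-arylation a four-membered oxete, so only C4 can couple within the molecule. Intermolecular arylation of the C2 enolate is held back by the high dilution, and the bulky phosphine favours reductive elimination at the congested carbon.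

Step 8
Reactants: 13 tert-butyl (2S)-1-[3-(benzyloxy)-4-methoxyphenyl]-6,7-dimethoxy-2-methyl-4-oxo-1,2,3,4-tetrahydronaphthalene-1-carboxylate
Product: 15 tert-butyl (2S)-1-[3-(benzyloxy)-4-methoxyphenyl]-6,7-dimethoxy-2,3-dimethyl-4-oxo-1,2,3,4-tetrahydronaphthalene-1-carboxylate (epimers at C1 and at the new C3; tetralone C2 methyl expected mainly trans to the C3 methyl), via lithium ketone enolate 14 (not isolated)
Conditions: LiN(i-Pr)2 (1.1 equiv), THF, −78 °C; MeI, −78 → −40 °C
Reagents that add atoms: iodomethane, CI
Why: Alkylation of a kinetic lithium ketone enolate; tetralone C2 is the only enolisable position because C4 is quaternary. Iodomethane should approach anti to the neighbouring C3 methyl, and the ratio is not critical since C2 is equilibrated in step 10.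

Step 9
Reactants: 15 tert-butyl (2S)-1-[3-(benzyloxy)-4-methoxyphenyl]-6,7-dimethoxy-2,3-dimethyl-4-oxo-1,2,3,4-tetrahydronaphthalene-1-carboxylate
Product: 17 (3R,4R)-4-[3-(benzyloxy)-4-methoxyphenyl]-6,7-dimethoxy-2,3-dimethyl-3,4-dihydronaphthalen-1(2H)-one (mixture of C2 epimers), via carboxylic acid 16 (not isolated)
Conditions: CF3CO2H, CH2Cl2, 0 °C → rt; evaporate; Et3N, DMSO–H2O, 80 °C
Reagents that add atoms: none
Why: Acidolysis of the tert-butyl ester (loss of isobutene), then base-promoted decarboxylation of an arylacetic acid whose carbanion is conjugated through ring A with the C1 carbonyl (a vinylogous β-keto acid, the same class as the decarboxylation of nitroarylacetic acids); both C4 epimers give the same dienolate. Protonation at C4 is kinetic: A(1,2) strain with the C4 aryl group pushes the C3 methyl pseudoaxial, the proton arrives on the opposite face, and the aryl group ends cis to the C3 methyl (4R). The weak amine base and the water present should protonate the dienolate faster than C4–H can be removed again.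

Step 10
Reactants: 17 (3R,4R)-4-[3-(benzyloxy)-4-methoxyphenyl]-6,7-dimethoxy-2,3-dimethyl-3,4-dihydronaphthalen-1(2H)-one (mixture of C2 epimers)
Product: 18 (2S,3R,4R)-4-[3-(benzyloxy)-4-methoxyphenyl]-6,7-dimethoxy-2,3-dimethyl-3,4-dihydronaphthalen-1(2H)-one
Conditions: NaOMe (cat.), MeOH, rt
Reagents that add atoms: none
Why: Base-mediated epimerisation α to a ketone through the enolate (thermodynamic control); the 2,3-trans isomer with both methyls equatorial and the aryl group pseudoaxial is the more stable. C4–H, whose removal would dearomatise ring A, should not exchange under these mild conditions.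

Step 11
Reactants: 18 (2S,3R,4R)-4-[3-(benzyloxy)-4-methoxyphenyl]-6,7-dimethoxy-2,3-dimethyl-3,4-dihydronaphthalen-1(2H)-one
Product: 19 (2S,3R,4R)-4-(3-hydroxy-4-methoxyphenyl)-6,7-dimethoxy-2,3-dimethyl-3,4-dihydronaphthalen-1(2H)-one
Conditions: H2 (1 atm), Pd/C (10% Pd on carbon), EtOAc, rt
Reagents that add atoms: none
Why: Hydrogenolysis of a benzyl aryl ether; the electron-rich aryl ketone and the three stereocentres should be untouched at 1 atm and room temperature if the reaction is stopped when uptake ends.

## Compound list

1 | 3-methylglutaric anhydride (4-methyloxane-2,6-dione) | CC1CC(=O)OC(=O)C1 | starting material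
2 | (3R)-5-methoxy-3-methyl-5-oxopentanoic acid | OC(=O)C[C@@H](C)CC(=O)OC | intermediate
3 | 1-tert-butyl 5-methyl (3S)-3-methylpentanedioate | CC(C)(C)OC(=O)C[C@@H](C)CC(=O)OC | intermediate
4 | tert-butyl (3S)-5-[methoxy(methyl)amino]-3-methyl-5-oxopentanoate | CC(C)(C)OC(=O)C[C@@H](C)CC(=O)N(C)OC | intermediate
5 | 5-bromo-2-methoxyphenol | COc1ccc(Br)cc1O | starting material
6 | 2-(benzyloxy)-4-bromo-1-methoxybenzene | COc1ccc(Br)cc1OCc1ccccc1 | intermediate
7 | lithium ester enolate of 4 (not isolated) | CC(C)(C)OC(O[Li])=C[C@@H](C)CC(=O)N(C)OC | intermediate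
8 | chlorozinc ester enolate of 4, drawn C-bound (not isolated) | CC(C)(C)OC(=O)C([Zn]Cl)[C@@H](C)CC(=O)N(C)OC | intermediate
9 | tert-butyl (3S)-2-[3-(benzyloxy)-4-methoxyphenyl]-5-[methoxy(methyl)amino]-3-methyl-5-oxopentanoate, both C2 epimers | COc1ccc(C(C(=O)OC(C)(C)C)[C@@H](C)CC(=O)N(C)OC)cc1OCc1ccccc1 | intermediate
10 | 1,2-dibromo-4,5-dimethoxybenzene | COc1cc(Br)c(Br)cc1OC | starting material
11 | (2-bromo-4,5-dimethoxyphenyl)magnesium chloride, LiCl complex (not isolated) | COc1cc(Br)c([Mg]Cl)cc1OC | intermediate
12 | tert-butyl (3S)-2-[3-(benzyloxy)-4-methoxyphenyl]-5-(2-bromo-4,5-dimethoxyphenyl)-3-methyl-5-oxopentanoate, both C2 epimers | COc1ccc(C(C(=O)OC(C)(C)C)[C@@H](C)CC(=O)c2cc(OC)c(OC)cc2Br)cc1OCc1ccccc1 | intermediate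
13 | tert-butyl (2S)-1-[3-(benzyloxy)-4-methoxyphenyl]-6,7-dimethoxy-2-methyl-4-oxo-1,2,3,4-tetrahydronaphthalene-1-carboxylate, both C1 epimers | COc1ccc(C2(C(=O)OC(C)(C)C)c3cc(OC)c(OC)cc3C(=O)C[C@@H]2C)cc1OCc1ccccc1 | intermediate
14 | lithium ketone enolate of 13 (not isolated) | COc1ccc(C2(C(=O)OC(C)(C)C)c3cc(OC)c(OC)cc3C(O[Li])=C[C@@H]2C)cc1OCc1ccccc1 | intermediate
15 | tert-butyl (2S)-1-[3-(benzyloxy)-4-methoxyphenyl]-6,7-dimethoxy-2,3-dimethyl-4-oxo-1,2,3,4-tetrahydronaphthalene-1-carboxylate, epimers at C1 and C3 | COc1ccc(C2(C(=O)OC(C)(C)C)c3cc(OC)c(OC)cc3C(=O)C(C)[C@@H]2C)cc1OCc1ccccc1 | intermediate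
16 | (2S)-1-[3-(benzyloxy)-4-methoxyphenyl]-6,7-dimethoxy-2,3-dimethyl-4-oxo-1,2,3,4-tetrahydronaphthalene-1-carboxylic acid, epimers at C1 and C3 (not isolated) | COc1ccc(C2(C(=O)O)c3cc(OC)c(OC)cc3C(=O)C(C)[C@@H]2C)cc1OCc1ccccc1 | intermediate
17 | (3R,4R)-4-[3-(benzyloxy)-4-methoxyphenyl]-6,7-dimethoxy-2,3-dimethyl-3,4-dihydronaphthalen-1(2H)-one, C2 epimer mixture | COc1ccc([C@@H]2c3cc(OC)c(OC)cc3C(=O)C(C)[C@@H]2C)cc1OCc1ccccc1 | intermediate
18 | (2S,3R,4R)-4-[3-(benzyloxy)-4-methoxyphenyl]-6,7-dimethoxy-2,3-dimethyl-3,4-dihydronaphthalen-1(2H)-one | COc1ccc([C@@H]2c3cc(OC)c(OC)cc3C(=O)[C@@H](C)[C@@H]2C)cc1OCc1ccccc1 | intermediate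
19 | (2S,3R,4R)-4-(3-hydroxy-4-methoxyphenyl)-6,7-dimethoxy-2,3-dimethyl-3,4-dihydronaphthalen-1(2H)-one | COc1ccc([C@@H]2c3cc(OC)c(OC)cc3C(=O)[C@@H](C)[C@@H]2C)cc1O | target

## Step count and least certain steps

Total steps: 11. Longest linear sequence: 10 (steps 1, 2, 3, 5, 6, 7, 8, 9, 10, 11); step 4 is a one-step side branch. The enantiomeric purity of 19 is that of 2.

**Step 7 (key step).** Three things may go wrong. The C2 ketone enolate of one molecule may be arylated by the arylpalladium of another, giving oligomers. The C–Br bond may be reduced through β-hydride elimination from a palladium enolate. If mono-enolate persists, retro-Michael and Michael reactions across C3–C4 could erode C3 while reductive elimination at the crowded carbon is slow. The fallback removes the ketone enolate altogether. Starting from 12, NaBH4 in MeOH gives the carbinol F1 and TBSOTf with 2,6-lutidine gives the silyl ether F2. The same palladium closure, now with the ester enolate as the only enolate, gives the cyclised silyl ether F3. Bu4NF frees the cyclised carbinol F4, and Dess–Martin periodinane oxidises it to 13, where the route resumes.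

**Step 9.** Loss of CO2 may need temperatures at which protonation is no longer kinetic. The proton may also arrive with poor facial selectivity, or C4 may equilibrate afterwards. The fallback replaces the carbanion by a radical. Starting from 15, the acid 16 is isolated after the trifluoroacetic acid treatment. It is converted with (COCl)2 and then NaC5H4NOS (sodium pyridine-2-thiolate 1-oxide) into the O-acyl thiohydroxamate F5. Photolysis with Bu3SnH (Barton reductive decarboxylation) should deliver hydrogen from the bulky stannane anti to the C3 methyl under neutral conditions, giving 17.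

**Step 5.** The amide base may enolise the amide arm or strip the N-methoxy group, and the β-branched zinc enolate may couple sluggishly. The fallback changes the acyl-transfer group. Starting from 3, magnesium morpholide (morpholine, i-PrMgCl) gives the morpholine amide F6. The same zinc-enolate arylation with 6 gives the arylated morpholine amide F7. Acylation of 11 by F7 then gives 12 directly, bypassing 4 and 9.

**Step 6.** The ortho-bromoarylmagnesium may eliminate to the aryne before a slow addition to the amide is complete, and part of it may be spent deprotonating the α-aryl ester. The fallback uses a more electrophilic acceptor. Starting from 9, i-Bu2AlH at −78 °C gives the aldehyde F8. Reagent 11 adds to it at −40 °C to give the carbinol F1, and Dess–Martin periodinane oxidises F1 to 12.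

**Step 1.** The methanolysis may select incompletely between the two carbonyl groups, and every later compound inherits that deficit. The fallback is enzymatic. Starting from 1, MeOH with catalytic H2SO4 gives dimethyl 3-methylglutarate F9. Hydrolysis with pig liver esterase at pH 7 is expected to give the same (R)-half-ester 2.

## Further compounds

F1 | step 7 | tert-butyl (3S)-2-[3-(benzyloxy)-4-methoxyphenyl]-5-(2-bromo-4,5-dimethoxyphenyl)-5-hydroxy-3-methylpentanoate, epimers at C2 and C5 | COc1ccc(C(C(=O)OC(C)(C)C)[C@@H](C)CC(O)c2cc(OC)c(OC)cc2Br)cc1OCc1ccccc1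
F2 | step 7 | tert-butyl (3S)-2-[3-(benzyloxy)-4-methoxyphenyl]-5-(2-bromo-4,5-dimethoxyphenyl)-5-[(tert-butyldimethylsilyl)oxy]-3-methylpentanoate, epimers at C2 and C5 | COc1ccc(C(C(=O)OC(C)(C)C)[C@@H](C)CC(O[Si](C)(C)C(C)(C)C)c2cc(OC)c(OC)cc2Br)cc1OCc1ccccc1
F3 | step 7 | tert-butyl (2S)-1-[3-(benzyloxy)-4-methoxyphenyl]-4-[(tert-butyldimethylsilyl)oxy]-6,7-dimethoxy-2-methyl-1,2,3,4-tetrahydronaphthalene-1-carboxylate, epimers at C1 and C4 | COc1ccc(C2(C(=O)OC(C)(C)C)c3cc(OC)c(OC)cc3C(O[Si](C)(C)C(C)(C)C)C[C@@H]2C)cc1OCc1ccccc1
F4 | step 7 | tert-butyl (2S)-1-[3-(benzyloxy)-4-methoxyphenyl]-4-hydroxy-6,7-dimethoxy-2-methyl-1,2,3,4-tetrahydronaphthalene-1-carboxylate, epimers at C1 and C4 | COc1ccc(C2(C(=O)OC(C)(C)C)c3cc(OC)c(OC)cc3C(O)C[C@@H]2C)cc1OCc1ccccc1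
F5 | step 9 | 2-thioxopyridin-1(2H)-yl (2S)-1-[3-(benzyloxy)-4-methoxyphenyl]-6,7-dimethoxy-2,3-dimethyl-4-oxo-1,2,3,4-tetrahydronaphthalene-1-carboxylate, epimers at C1 and C3 | COc1ccc(C2(C(=O)ON4C=CC=CC4=S)c3cc(OC)c(OC)cc3C(=O)C(C)[C@@H]2C)cc1OCc1ccccc1
F6 | step 5 | tert-butyl (3S)-3-methyl-5-(morpholin-4-yl)-5-oxopentanoate | CC(C)(C)OC(=O)C[C@@H](C)CC(=O)N1CCOCC1
F7 | step 5 | tert-butyl (3S)-2-[3-(benzyloxy)-4-methoxyphenyl]-3-methyl-5-(morpholin-4-yl)-5-oxopentanoate, both C2 epimers | COc1ccc(C(C(=O)OC(C)(C)C)[C@@H](C)CC(=O)N2CCOCC2)cc1OCc1ccccc1
F8 | step 6 | tert-butyl (3S)-2-[3-(benzyloxy)-4-methoxyphenyl]-3-methyl-5-oxopentanoate, both C2 epimers | COc1ccc(C(C(=O)OC(C)(C)C)[C@@H](C)CC=O)cc1OCc1ccccc1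
F9 | step 1 | dimethyl 3-methylpentanedioate | COC(=O)CC(C)CC(=O)OC
A1 | alternative 1 | methyl 4-[4-methoxy-3-(methylsulfonyloxy)phenyl]-6,7-dimethoxy-3-methyl-1-oxo-1,2,3,4-tetrahydronaphthalene-2-carboxylate, 3,4-cis, C2 epimerisable | COc1ccc([C@@H]2c3cc(OC)c(OC)cc3C(=O)[C@@H](C(=O)OC)[C@@H]2C)cc1OS(C)(=O)=O
A2 | alternative 1 | methyl 4-(2-iodo-4,5-dimethoxyphenyl)-4-[4-methoxy-3-(methylsulfonyloxy)phenyl]-3-methylbutanoate, C3 and C4 configured as in the target | COc1ccc([C@H](c2cc(OC)c(OC)cc2I)[C@@H](C)CC(=O)OC)cc1OS(C)(=O)=O
A3 | alternative 2 | endo photoenol cycloadduct: all-cis 4-[3-(benzyloxy)-4-methoxyphenyl]-1-hydroxy-6,7-dimethoxytetralin fused at C2–C3 to the menthyloxy butyrolactone acetal | COc1ccc([C@@H]2c3cc(OC)c(OC)cc3[C@H](O)[C@@H]3C(=O)O[C@@H](O[C@@H]4C[C@H](C)CC[C@H]4C(C)C)[C@H]23)cc1OCc1ccccc1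
A4 | alternative 2 | 2-[3-(benzyloxy)-4-methoxybenzyl]-4,5-dimethoxybenzaldehyde | COc1ccc(Cc2cc(OC)c(OC)cc2C=O)cc1OCc1ccccc1
A5 | alternative 2 | (5R)-5-[(1R,2S,5R)-menthyloxy]furan-2(5H)-one | O=C1C=C[C@H](O[C@@H]2C[C@H](C)CC[C@H]2C(C)C)O1
A6 | alternative 3 | tert-butyl{[4-(3-benzyloxy-4-methoxyphenyl)-6,7-dimethoxy-2,3-dimethyl-1,2-dihydronaphthalen-1-yl]oxy}dimethylsilane, C1 and C2 configured as in the SMILES | COc1ccc(C2=C(C)[C@@H](C)[C@H](O[Si](C)(C)C(C)(C)C)c3cc(OC)c(OC)cc23)cc1OCc1ccccc1
A7 | alternative 3 | 4-[2-(3-benzyloxy-4-methoxybenzoyl)-4,5-dimethoxyphenyl]-4-[(tert-butyldimethylsilyl)oxy]-3-methylbutan-2-one, C3 and C4 configured as in the SMILES | COc1ccc(C(=O)c2cc(OC)c(OC)cc2[C@@H](O[Si](C)(C)C(C)(C)C)[C@H](C)C(C)=O)cc1OCc1ccccc1
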